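## Structural features

The target is a 1,2,4-trisubstituted benzene in which C1 carries the quaternary carbon of an oxirane, C2 an isobutyryloxy group and C4, para to the oxirane, a hydroxymethyl group. The oxirane is 2,2-disubstituted: besides the aryl ring and the ring CH2–O, its quaternary carbon bears a CH2–O–pentanoyl arm, so the core is a masked 2-arylglycerol. That carbon is the only stereocentre (R) and has no stereogenic neighbour, so its control must be absolute. Its two oxygenated one-carbon arms differ only in what sits on oxygen, ring versus acyl. The configuration is therefore lost whenever the arms change roles without inversion at the centre, as in an acyl shift between the two primary oxygens of an open diol monoester, whereas epoxide migration in a free epoxy alcohol exchanges the arms with inversion and returns the same enantiomer. The fragile groups are the benzylic, fully substituted epoxide (acid, Lewis acid), the aryl isobutyrate (an activated ester, sensitive to hydride, alkoxide and basic fluoride), the primary pentanoate (alcoholysis, migration) and the free benzylic alcohol. The real difficulty is twofold: to make the tetrasubstituted benzylic C–O stereocentre enantioselectively, and to sort four oxygens into two different esters, one ether ring and one free hydroxyl without harming the others. The key step exploits the position of the C1(aryl)–C(quaternary) bond, ortho to the phenolic oxygen and para to the hydroxymethyl carbon, which is the site from which a metal-bound 3-substituted phenoxide attacks a carbonyl group; the quaternary carbon derives from a ketone whose two flanks (ester carbon, bromomethyl) are constitutionally different from the start.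

## Logic of the disconnections

**12 to 11.** The benzylic O–H is traced to an O–Si bond. The hydroxymethyl oxygen must stay masked while hydride, acid chloride, base and a second acylation act elsewhere, and a primary silyl ether can be removed last without acid or strong base. The skeleton is unchanged, but the chemoselectivity problems of a free primary alcohol disappear. The forward step must cleave Si–O with buffered fluoride so that the aryl ester and the oxirane of 11 survive.

**11 to 9 (through 10).** The aryl O–C(acyl) bond of the isobutyrate is cut and the phenol oxygen returns to a silyl ether. The aryl ester is the most electrophilic ester in the molecule and would not survive hydride or alkoxide, so it is placed after both. The forward step must cleave the aryl O–Si bond of 9 in preference to the alkyl O–Si bond, and 10 must be acylated before it can react otherwise.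

**9 to 8.** The oxirane CH2–O bond is cut, giving the bromohydrin. Cutting at the methylene and not at the quaternary carbon keeps the stereocentre out of the bond-forming event. The strained, acid-labile ring is then absent for most of the route. The forward step needs a base adequate for a tertiary alcohol yet harmless to a primary ester and an aryl silyl ether, hence carbonate in an aprotic solvent.

**8 to 6 and 7.** The pentanoate C(acyl)–O bond is cut. The ester is put on while the second arm is still a bromomethyl group, so it can shuttle only between the primary and the tertiary oxygen and never to the other arm; the configuration cannot be lost in this way. Acylating before ring closure also spares the base-sensitive benzylic epoxide a free neighbouring hydroxyl. The forward step needs primary-over-tertiary hydroxyl selectivity, which the steric difference in 6 supplies.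

**6 to 5.** The primary carbinol carbon is taken back to the ethyl ester; the bond cleaved in the forward sense is C–O(ethyl). This makes the two one-carbon arms different from the outset, one an ester carbon and the other a bromomethyl. The forward step needs a hydride that reduces an α-hydroxy ester and leaves C–Br and Si–O alone.

**5 to 4.** The aryl O–Si bond is cut to reveal the free phenol that the key step produces. The phenol must be capped before any basic step, because its phenoxide would displace the bromide in a 5-exo closure. The forward step needs a base too weak to ionise the phenol appreciably.

**4 to 2 and 3.** The aryl–C(quaternary) bond is cut. It is the only skeletal C–C disconnection and the one that creates the stereocentre. It divides the molecule into an arene and a three-carbon ketoester, both simple. The forward step needs ortho regiocontrol, a choice between two ortho sites, face selectivity at the ketone, and carbonyl addition in preference to bromide displacement.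

**2 to 1.** The benzylic O–Si bond is cut. The aliphatic oxygen is masked so that only the phenol binds titanium in the key step. The forward step needs silylation of the aliphatic hydroxyl of 1 in preference to the phenol.

## Other disconnections considered

Alternative 1: The cut runs through the oxirane itself. The C(quaternary)–CH2 and CH2–O bonds are both removed, leading back to the aryl ketone 1-[2-(allyloxy)-4-(triisopropylsilyloxymethyl)phenyl]-2-(4-methoxybenzyloxy)ethan-1-one A2 and the one-carbon ylide dimethyloxosulfonium methylide A3.

- **Forward key step:** A3 would add to the ketone of A2 under LaLi3(binaphthoxide)3 (trivalent lanthanum) with a phosphine oxide additive, and the betaine would close to (2R)-2-[2-(allyloxy)-4-(triisopropylsilyloxymethyl)phenyl]-2-[(4-methoxybenzyloxy)methyl]oxirane A1.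
- **In its favour:** in A1 the ring and the stereocentre come from one catalytic Corey–Chaykovsky step, and the ring carbons arrive at their final oxidation level. No bromohydrin is ever present, so the hazard of a phenoxide displacing bromide does not arise. On these points it is better than the chosen plan.
- **Against it here:** this catalysis discriminates best between a small methyl and a large group. A2 offers an ortho-alkoxyaryl ring twisted out of conjugation against a CH2OPMB group that can also bind the lithium and lanthanum centres, so the facial preference is hard to foresee. A2 needs an ortho-acylation of a protected phenol and an α-oxygenation, about four to five steps. After the key step the PMB group of A1 must be removed oxidatively beside an acid-sensitive benzylic epoxide on an electron-rich ring, which is a chemoselectivity risk. The free epoxy alcohol exposed there is configurationally safe, because epoxide migration would exchange the two CH2O arms with inversion and return the same enantiomer, but it is prone to intermolecular opening under base. Pentanoylation, removal of the allyl ether with Pd(PPh3)4 (zerovalent palladium), isobutyrylation and desilylation would follow.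
- **Comparison:** both plans use a binaphthoxide catalyst and both extend a known enantioselective reaction to a new substrate, so on catalyst control they are equals. Structurally the alternative makes the epoxide early and carries it through three deprotections, while the chosen plan keeps it latent as a bromohydrin until step 6 of 8. Mechanistically the alternative must distinguish two ketone flanks of similar size in an open addition, the chosen plan two flanks of a chelated ketone in a closed transition state. In step count the alternative would need about eleven against eight.

Alternative 2: The cut is the C(quaternary)–O bond of the tertiary carbinol, with a vinyl group standing in for one CH2O arm.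

- **Forward key step:** Pd2(dba)3 (zerovalent palladium) with a chiral phosphoramidite would ionise racemic 4-[4-(tert-butyldimethylsilyloxymethyl)-2-(triisopropylsilyloxy)phenyl]-4-vinyl-1,3-dioxolan-2-one A5 with decarboxylation. The oxygen nucleophile water A6 would attack the aryl-bearing terminus of the allyl complex to give (2R)-2-[4-(tert-butyldimethylsilyloxymethyl)-2-(triisopropylsilyloxy)phenyl]but-3-ene-1,2-diol A4.
- **In its favour:** the process is stereoconvergent, so a racemate is funnelled into one enantiomer, and A6 is the cheapest possible reagent. The reaction type is established for 4-aryl-4-vinyl carbonates, a closer precedent than bromopyruvate offers the chosen step; on precedent and on tolerance of racemic input it is better. In A4 the three carbon substituents of the stereocentre are clearly different, so no arm-exchange pathway exists at that stage.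
- **Against it here:** the bulky ortho-silyloxy group would hinder both ionisation and attack at the branched terminus. A5 has to be made from an α-hydroxy aryl ketone by vinyl addition and carbonate formation. With the configuration of A4, the primary hydroxyl must become the oxirane CH2 (sulfonylation and closure) and the vinyl group must be ozonised and reduced to the CH2O-pentanoyl arm. That passes through a vinyl oxirane, an epoxy aldehyde and a free epoxy alcohol, three sensitive intermediates, before the pentanoate can be put on. One carbon is introduced only to be removed.
- **Comparison:** the alternative forms the C–O bond at the stereocentre by outer-sphere attack of A6 on an allyl complex; the chosen plan forms the C–C bond by inner-sphere delivery from a titanium-bound aryloxide. The silyl protection problem is the same in both, so there they are equals. In step count the alternative is clearly longer, about twelve or more.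

Alternative 3: The cut is the pentanoate C(acyl)–O bond, leading back to the prochiral triol 2-[2-(allyloxy)-4-(triisopropylsilyloxymethyl)phenyl]propane-1,2,3-triol A8 and the acyl donor vinyl pentanoate A9.

- **Forward key step:** a lipase would transfer the acyl group of A9 to one enantiotopic CH2OH of A8, giving (2R)-2-[2-(allyloxy)-4-(triisopropylsilyloxymethyl)phenyl]-2,3-dihydroxypropyl pentanoate A7.
- **In its favour:** the acyl group that A9 delivers is the target's own, so one step sets the stereocentre and installs a final substituent, which is better than the chosen plan on this point. A desymmetrisation can in principle convert all material, the conditions are mild and metal-free, and enzyme screening is cheap. The remaining CH2OH of A7 becomes the oxirane carbon directly by sulfonylation and closure.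
- **Against it here:** the prochiral centre of A8 is fully substituted and carries a tertiary hydroxyl and a bulky ortho-substituted aryl group. Recognition of such centres is strongly substrate-dependent, and which CH2OH is acylated cannot be predicted. A 1,3-acyl shift between the two primary oxygens of A7 through a six-membered intermediate converts it into its enantiomer, so every basic step afterwards threatens the enantiopurity. Over-acylation to a diester would compete. A8 requires an ortho-metallated phenol ether and a protected dihydroxyacetone, or a dihydroxylation.
- **Comparison:** in the chosen plan the two arms are constitutionally different (ester carbon, CH2Br) and never become interconvertible, which is its main structural advantage over a route through A7. The step counts are about equal. The allyl ether would need Pd(PPh3)4 (zerovalent palladium) late, against fluoride in the chosen plan.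

Key step: step 2

Assumption: a single antipode of BINOL is used in step 2; which antipode leads to (S)-4 depends on the sense of induction for the CH2Br/CO2Et pair, to be established on the first run.

## Route

Step 1
Reactants: 1 3-hydroxybenzyl alcohol
Product: 2 3-(triisopropylsilyloxymethyl)phenol
Conditions: TIPSCl (1.05 equiv), imidazole, DMF, 0 °C
Reagents that add atoms: triisopropylsilyl chloride, CC(C)[Si](Cl)(C(C)C)C(C)C
Why: Silylation through the N-silylimidazolium; the un-ionised primary benzylic alcohol is the better nucleophile towards the bulky silicon electrophile than the un-ionised phenol, so one equivalent at 0 °C should take the aliphatic hydroxyl first, and no stereocentre is involved.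

Step 2
Reactants: 2 3-(triisopropylsilyloxymethyl)phenol; 3 ethyl bromopyruvate
Product: 4 ethyl (2S)-3-bromo-2-hydroxy-2-[2-hydroxy-4-(triisopropylsilyloxymethyl)phenyl]propanoate
Conditions: Ti(OiPr)4 (10 mol %), BINOL (20 mol %, whichever enantiomer leads to (S)-4), 4 Å MS, toluene, −20 → 0 °C
Reagents that add atoms: none
Why: Phenol 2 exchanges for an isopropoxide on the chiral binaphthoxide complex of tetravalent titanium and 3 binds the same metal through its ketone and ester oxygens; the ortho carbon of the bound aryloxide then adds to the activated ketone carbon through a closed six-membered transition state, the dienone tautomerises back to the arene, and protonolysis by fresh 2 releases 4. The closest known reaction type is the enantioselective ortho Friedel–Crafts hydroxyalkylation of phenols with activated α-ketoesters such as ethyl trifluoropyruvate under Ti(OiPr)4/BINOL catalysts, together with the ortho-specific hydroxyalkylation of metal phenoxides by pyruvates; the bromomethyl ketone is a less activated member of the same class. No ring is closed. The one new stereocentre, the tertiary carbinol carbon, is set under catalyst control: the binaphthoxide shields one face of the chelated ketone, whose flanks are distinguished because CO2Et is held in the chelate while CH2Br points away, and the (S)-configuration is the one needed. Ortho over para attack follows from delivery by the titanium-bound oxygen, and of the two ortho carbons C6 (para to the silyloxymethyl group) is open while C2 is flanked on both sides. Addition to the carbonyl must win over displacement of bromide, which the non-basic medium secures because no free phenoxide is present, and the bulky TIPS ether keeps the benzylic oxygen off the metal.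

Step 3
Reactants: 4 ethyl (2S)-3-bromo-2-hydroxy-2-[2-hydroxy-4-(triisopropylsilyloxymethyl)phenyl]propanoate
Product: 5 ethyl (2S)-3-bromo-2-[2-(tert-butyldimethylsilyloxy)-4-(triisopropylsilyloxymethyl)phenyl]-2-hydroxypropanoate
Conditions: TBSCl, imidazole, DMF, 0 °C
Reagents that add atoms: tert-butyldimethylsilyl chloride, CC(C)(C)[Si](C)(C)Cl
Why: Silylation of the phenol through the N-silylimidazolium; the tertiary carbinol is inert to TBSCl, and imidazole is too weak a base to build up the phenoxide that could displace bromide (5-exo) or lactonise onto the ester, so the stereocentre and the bromohydrin should stay intact.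

Step 4
Reactants: 5 ethyl (2S)-3-bromo-2-[2-(tert-butyldimethylsilyloxy)-4-(triisopropylsilyloxymethyl)phenyl]-2-hydroxypropanoate
Product: 6 (2S)-3-bromo-2-[2-(tert-butyldimethylsilyloxy)-4-(triisopropylsilyloxymethyl)phenyl]propane-1,2-diol
Conditions: LiBH4, THF, 0 °C
Reagents that add atoms: none
Why: Chelation-assisted hydride reduction of the α-hydroxy ester to the primary alcohol; the neopentyl-type C–Br bond and both silyl ethers are inert to LiBH4 at 0 °C, the boron-bound alkoxides are too weakly nucleophilic to close the oxirane early, and the quaternary stereocentre is not involved.

Step 5
Reactants: 6 (2S)-3-bromo-2-[2-(tert-butyldimethylsilyloxy)-4-(triisopropylsilyloxymethyl)phenyl]propane-1,2-diol; 7 pentanoyl chloride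
Product: 8 (2S)-3-bromo-2-[2-(tert-butyldimethylsilyloxy)-4-(triisopropylsilyloxymethyl)phenyl]-2-hydroxypropyl pentanoate
Conditions: pyridine, CH2Cl2, −20 → 0 °C
Reagents that add atoms: none
Why: Selective O-acylation with an acid chloride; the primary hydroxyl reacts while the tertiary benzylic hydroxyl, crowded by the ortho-silyloxyaryl group, does not, and pyridine is too weak a base to trigger ring closure.

Step 6
Reactants: 8 (2S)-3-bromo-2-[2-(tert-butyldimethylsilyloxy)-4-(triisopropylsilyloxymethyl)phenyl]-2-hydroxypropyl pentanoate
Product: 9 [(2R)-2-[2-(tert-butyldimethylsilyloxy)-4-(triisopropylsilyloxymethyl)phenyl]oxiran-2-yl]methyl pentanoate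
Conditions: K2CO3, MeCN, 25 °C
Reagents that add atoms: none
Why: Intramolecular Williamson etherification (3-exo-tet); the tertiary alkoxide displaces bromide at the neighbouring CH2, so the new C–O bond forms at the methylene and the quaternary centre keeps its spatial arrangement (the descriptor changes from S to R only through the change in priorities), while aprotic MeCN avoids alcoholysis of the pentanoate and any reversible 1,2-acyl shift is drained by the irreversible ring closure.

Step 7
Reactants: 9 [(2R)-2-[2-(tert-butyldimethylsilyloxy)-4-(triisopropylsilyloxymethyl)phenyl]oxiran-2-yl]methyl pentanoate
Product: 11 [(2R)-2-[2-(2-methylpropanoyloxy)-4-(triisopropylsilyloxymethyl)phenyl]oxiran-2-yl]methyl pentanoate, via tetrabutylammonium phenoxide 10 (not isolated)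
Conditions: TBAF (1.05 equiv), THF, −40 °C; then (iPrCO)2O, −40 → 0 °C
Reagents that add atoms: isobutyric anhydride, CC(C)C(=O)OC(=O)C(C)C
Why: One-pot fluoride desilylation and acylation; fluoride cleaves the aryl O–Si bond much faster than the alkyl O–TIPS bond because phenoxide is the better leaving group, the phenoxide 10 is acylated at once by the anhydride, and its attack on the oxirane CH2 would be a geometrically disfavoured 5-endo opening, so epoxide and stereocentre should persist.

Step 8
Reactants: 11 [(2R)-2-[2-(2-methylpropanoyloxy)-4-(triisopropylsilyloxymethyl)phenyl]oxiran-2-yl]methyl pentanoate
Product: 12 [(2R)-2-[4-(hydroxymethyl)-2-(2-methylpropanoyloxy)phenyl]oxiran-2-yl]methyl pentanoate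
Conditions: TBAF, AcOH (1:1), THF, 0 → 25 °C
Reagents that add atoms: none
Why: Fluoride-mediated cleavage of the primary TIPS ether; buffering with acetic acid keeps the medium near neutral, so the aryl ester should not be cleaved by basic fluoride or alkoxide and the benzylic epoxide should not be opened by acid, and no stereocentre is touched.

## Compound list

1 | 3-hydroxybenzyl alcohol | OCc1cccc(O)c1 | starting material
2 | 3-(triisopropylsilyloxymethyl)phenol | Oc1cccc(CO[Si](C(C)C)(C(C)C)C(C)C)c1 | intermediate
3 | ethyl bromopyruvate (ethyl 3-bromo-2-oxopropanoate) | CCOC(=O)C(=O)CBr | starting material
4 | ethyl (2S)-3-bromo-2-hydroxy-2-[2-hydroxy-4-(triisopropylsilyloxymethyl)phenyl]propanoate | CCOC(=O)[C@@](O)(c1ccc(CO[Si](C(C)C)(C(C)C)C(C)C)cc1O)CBr | intermediate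
5 | ethyl (2S)-3-bromo-2-[2-(tert-butyldimethylsilyloxy)-4-(triisopropylsilyloxymethyl)phenyl]-2-hydroxypropanoate | CCOC(=O)[C@@](O)(c1ccc(CO[Si](C(C)C)(C(C)C)C(C)C)cc1O[Si](C)(C)C(C)(C)C)CBr | intermediate
6 | (2S)-3-bromo-2-[2-(tert-butyldimethylsilyloxy)-4-(triisopropylsilyloxymethyl)phenyl]propane-1,2-diol | OC[C@@](O)(c1ccc(CO[Si](C(C)C)(C(C)C)C(C)C)cc1O[Si](C)(C)C(C)(C)C)CBr | intermediate
7 | pentanoyl chloride | CCCCC(=O)Cl | starting material
8 | (2S)-3-bromo-2-[2-(tert-butyldimethylsilyloxy)-4-(triisopropylsilyloxymethyl)phenyl]-2-hydroxypropyl pentanoate | CCCCC(=O)OC[C@@](O)(c1ccc(CO[Si](C(C)C)(C(C)C)C(C)C)cc1O[Si](C)(C)C(C)(C)C)CBr | intermediate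
9 | [(2R)-2-[2-(tert-butyldimethylsilyloxy)-4-(triisopropylsilyloxymethyl)phenyl]oxiran-2-yl]methyl pentanoate | CCCCC(=O)OC[C@@]1(c2ccc(CO[Si](C(C)C)(C(C)C)C(C)C)cc2O[Si](C)(C)C(C)(C)C)CO1 | intermediate
10 | tetrabutylammonium 2-[(2R)-2-(pentanoyloxymethyl)oxiran-2-yl]-5-(triisopropylsilyloxymethyl)phenoxide | CCCCC(=O)OC[C@@]1(c2ccc(CO[Si](C(C)C)(C(C)C)C(C)C)cc2[O-])CO1.CCCC[N+](CCCC)(CCCC)CCCC | intermediate
11 | [(2R)-2-[2-(2-methylpropanoyloxy)-4-(triisopropylsilyloxymethyl)phenyl]oxiran-2-yl]methyl pentanoate | CCCCC(=O)OC[C@@]1(c2ccc(CO[Si](C(C)C)(C(C)C)C(C)C)cc2OC(=O)C(C)C)CO1 | intermediate
12 | [(2R)-2-[4-(hydroxymethyl)-2-(2-methylpropanoyloxy)phenyl]oxiran-2-yl]methyl pentanoate | CCCCC(=O)OC[C@@]1(c2ccc(CO)cc2OC(=O)C(C)C)CO1 | target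

## Step count and least certain steps

Total: 8 steps. Longest linear sequence: 8 steps (1 to 12); 3 and 7 are used as purchased.

**Step 2 (key step).**
- **Risk:** low turnover and eroded facial selectivity. Bromopyruvate is less electrophilic than the fluorinated ketoesters on which this catalysis is established. The product, an α-hydroxy ester with a neighbouring phenol, can hold on to titanium. CH2Br and CO2Et differ less than CF3 and CO2Et. Attack at the C–Br carbon or enolisation of the ketone may compete.
- **Fallback:** stereocontrol is given up and replaced by resolution. From 2 and 3, the aryloxide is formed stoichiometrically with achiral TiCl(OiPr)3 in CH2Cl2 and added to 3 at −20 °C. This ortho-specific hydroxyalkylation of a metal phenoxide by an α-ketoester should give racemic ethyl 3-bromo-2-hydroxy-2-[2-hydroxy-4-(triisopropylsilyloxymethyl)phenyl]propanoate F1. Preparative chromatography on a chiral stationary phase then separates the (S)-enantiomer, which is 4 and rejoins the route there, from ethyl (2R)-3-bromo-2-hydroxy-2-[2-hydroxy-4-(triisopropylsilyloxymethyl)phenyl]propanoate F2, which is set aside.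

**Step 1.**
- **Risk:** silylation at the phenol, or double silylation, if the discrimination between the two hydroxyls is weaker with the bulky chloride than expected. That would leave mixtures which cost material at the very start.
- **Fallback:** from 1, exhaustive silylation (TIPSCl in excess, imidazole, DMF) should give triisopropyl[3-(triisopropylsilyloxymethyl)phenoxy]silane F3. Its aryl O–Si bond alone is then cleaved with KHF2 in MeOH at 25 °C, a reagent that attacks phenolic but not alkyl silyl ethers, returning to the route at 2.

**Step 6.**
- **Risk:** transfer of the pentanoyl group, or of the aryl silyl group, to the tertiary alkoxide in competition with ring closure; a phenoxide set free in this way would displace the bromide. A sluggish heterogeneous deprotonation would lengthen the exposure.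
- **Fallback:** the order of ring closure and acylation is reversed. From 6, K2CO3 in MeCN closes the oxirane while no ester is present, giving [(2S)-2-[2-(tert-butyldimethylsilyloxy)-4-(triisopropylsilyloxymethyl)phenyl]oxiran-2-yl]methanol F4. The descriptor is S only because the priorities change; the spatial arrangement is that of 9. F4 is acylated at once with 7 and pyridine in CH2Cl2 at 0 °C, returning to the route at 9. The price is a primary hydroxyl beside the epoxide. Migration of the epoxide to the other arm would be degenerate here and would return the same enantiomer, so the concern is not the configuration but intermolecular opening of the epoxide by the primary alkoxide, and the base contact is kept brief for that reason.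

**Step 8.**
- **Risk:** slow cleavage of the hindered TIPS ether under buffered fluoride, so that prolonged exposure leads to loss or transfer of the aryl isobutyrate or to opening of the benzylic epoxide.
- **Fallback:** both silyl groups are removed before the aryl ester exists. From 9, unbuffered TBAF in THF at 0 °C should give [(2R)-2-[2-hydroxy-4-(hydroxymethyl)phenyl]oxiran-2-yl]methyl pentanoate F5. Its phenol is then acylated selectively through the phenoxide (isobutyric anhydride, one equivalent, K2CO3, acetone, 0 °C), the far more acidic phenol reacting before the benzylic alcohol. This returns to the route at 12 and also bypasses step 7.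

## Further compounds

F1 | step 2 | racemic ethyl 3-bromo-2-hydroxy-2-[2-hydroxy-4-(triisopropylsilyloxymethyl)phenyl]propanoate | CCOC(=O)C(O)(c1ccc(CO[Si](C(C)C)(C(C)C)C(C)C)cc1O)CBr
F2 | step 2 | ethyl (2R)-3-bromo-2-hydroxy-2-[2-hydroxy-4-(triisopropylsilyloxymethyl)phenyl]propanoate | CCOC(=O)[C@](O)(c1ccc(CO[Si](C(C)C)(C(C)C)C(C)C)cc1O)CBr
F3 | step 1 | triisopropyl[3-(triisopropylsilyloxymethyl)phenoxy]silane | CC(C)[Si](OCc1cccc(O[Si](C(C)C)(C(C)C)C(C)C)c1)(C(C)C)C(C)C
F4 | step 6 | [(2S)-2-[2-(tert-butyldimethylsilyloxy)-4-(triisopropylsilyloxymethyl)phenyl]oxiran-2-yl]methanol | OC[C@@]1(c2ccc(CO[Si](C(C)C)(C(C)C)C(C)C)cc2O[Si](C)(C)C(C)(C)C)CO1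
F5 | step 8 | [(2R)-2-[2-hydroxy-4-(hydroxymethyl)phenyl]oxiran-2-yl]methyl pentanoate | CCCCC(=O)OC[C@@]1(c2ccc(CO)cc2O)CO1
A1 | alternative 1 | (2R)-2-[2-(allyloxy)-4-(triisopropylsilyloxymethyl)phenyl]-2-[(4-methoxybenzyloxy)methyl]oxirane | COc1ccc(COC[C@@]2(c3ccc(CO[Si](C(C)C)(C(C)C)C(C)C)cc3OCC=C)CO2)cc1
A2 | alternative 1 | 1-[2-(allyloxy)-4-(triisopropylsilyloxymethyl)phenyl]-2-(4-methoxybenzyloxy)ethan-1-one | COc1ccc(COCC(=O)c2ccc(CO[Si](C(C)C)(C(C)C)C(C)C)cc2OCC=C)cc1
A3 | alternative 1 | dimethyloxosulfonium methylide | C[S+](C)(=O)[CH2-]
A4 | alternative 2 | (2R)-2-[4-(tert-butyldimethylsilyloxymethyl)-2-(triisopropylsilyloxy)phenyl]but-3-ene-1,2-diol | C=C[C@@](O)(c1ccc(CO[Si](C)(C)C(C)(C)C)cc1O[Si](C(C)C)(C(C)C)C(C)C)CO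
A5 | alternative 2 | racemic 4-[4-(tert-butyldimethylsilyloxymethyl)-2-(triisopropylsilyloxy)phenyl]-4-vinyl-1,3-dioxolan-2-one | C=CC1(c2ccc(CO[Si](C)(C)C(C)(C)C)cc2O[Si](C(C)C)(C(C)C)C(C)C)COC(=O)O1
A6 | alternative 2 | water | O
A7 | alternative 3 | (2R)-2-[2-(allyloxy)-4-(triisopropylsilyloxymethyl)phenyl]-2,3-dihydroxypropyl pentanoate | CCCCC(=O)OC[C@@](O)(c1ccc(CO[Si](C(C)C)(C(C)C)C(C)C)cc1OCC=C)CO
A8 | alternative 3 | 2-[2-(allyloxy)-4-(triisopropylsilyloxymethyl)phenyl]propane-1,2,3-triol | OCC(O)(c1ccc(CO[Si](C(C)C)(C(C)C)C(C)C)cc1OCC=C)CO
A9 | alternative 3 | vinyl pentanoate | CCCCC(=O)OC=C
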